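The numbers of this flask were chosen freely; the result is computed.

An excess is asked for.

    partner + free catalyst + left-handed substrate → free catalyst + left-handed product (k1 = 0.39 M⁻² s⁻¹, Ea1 = 52.0 kJ mol⁻¹)
    partner + free catalyst + right-handed substrate → free catalyst + right-handed product (k2 = 0.17 M⁻² s⁻¹, Ea2 = 35.0 kJ mol⁻¹)
    left-handed substrate + racemization catalyst ⇌ right-handed substrate + racemization catalyst, rate k3*[racemization catalyst]*[left-handed substrate] forward; the back reaction follows from the equilibrium constant (k3 = 0.023 M⁻¹ s⁻¹, Ea3 = 46.0 kJ mol⁻¹)
    gas ⇌ partner, rate k4*(csat - [partner]) (k4 = 0.25 s⁻¹, csat = 200 mM)
    partner → decomposed reagent (k5 = 0.0020 s⁻¹, Ea5 = 98.0 kJ mol⁻¹)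
    2 racemization catalyst ⇌ resting dimer, settled at all times (K6 = 6.6 M⁻¹, ΔH6 = −1.00 kJ mol⁻¹)
    (constants at 25 °C)

| setting | south-west | north-east | east |
|---|---|---|---|
| left-handed substrate | 2.0 M | 2.0 M | 2.0 M |
| gas | 200 mM (held) | 200 mM (held) | 200 mM (held) |
| free catalyst | 82 mM | 82 mM | 82 mM |
| racemization catalyst | 78 mM | 78 mM | 78 mM |
| right-handed substrate | 2.0 M | 2.0 M | 2.0 M |
| time | 40 min | 40 min | 40 min |
| remark | at 10 °C until 8.0 min, from then on at 25 °C |  |  |
| temperature |  | 10 °C | 25 °C |

- free catalyst is single-handed; left-handed substrate and right-handed substrate are mirror images of each other, charged as a racemate, each of them at the stated concentration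
- a step written with two of one species runs at k times the square of its concentration and takes two of it each time
- at the start none of partner is dissolved
- constants are those at 25 °C; use the activation energies and enthalpies for any other temperature
- an excess is the difference of the two amounts in percent of their sum
- an excess is below zero if the other one leads

1. the flask with the highest excess of left-handed product over right-handed product ("all alike" if they lie within 1.5 percentage points) (south-west / north-east / east / all alike)
2. excess of left-handed product over right-handed product at the end, south-west
3. excess of left-handed product over right-handed product at the end, north-east
4. excess of left-handed product over right-handed product at the end, east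

Both substrates start equal, so at full conversion any excess has to come from what crosses between them. Free catalyst comes back after each turn and partner stays near steady, so each substrate decays pseudo-first-order, with a lifetime τL for the left-handed and τR for the right-handed. Consumption is taken as the main event and racemization as a correction to it. The right-handed substrate lingers, so a net amount crosses to the left-handed side, and each unit that crosses adds to left-handed product and takes from right-handed product. To first order the excess is (τR − τL)/τx, with τx the racemization time. The crossing narrows the gap that feeds it, which divides this by 1 + m, where m = (τL + τR)/τx. Written with the ceiling s = (τR − τL)/(τR + τL), the excess at full conversion, with the lifetimes held steady, is s·m/(1 + m).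

The dimer balance leaves 47.8 mM of racemization catalyst free, and with an enthalpy of −1.00 kJ mol⁻¹ that figure is kept for both temperatures. Partner is taken midway between saturation and its early balance of supply against use, which gives 0.173 M in east. East then has τL = 3.02 min, τR = 6.92 min and τx = 15.2 min. Its exchange number, the sum of the two lifetimes over the racemization time, is 0.656. With a ceiling of 39.3%, east should reach 15.6%.

Cooling to 10 °C divides racemization by 2.7, the right-handed step by 2.1 and the left-handed step by 3.04, since the exponent scales with activation energy. North-east therefore has a ceiling of 22.9% and, with partner at 0.188 M, an exchange number of 0.540. South-west, cold for 8.0 min and then warm, should land between the two.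

Turned round: with north-east's figures held, for north-east to lead, east's fraction m/(1 + m) would have to fall below 0.205, a bar lower than north-east's own fraction because east's ceiling is higher than north-east's. East's fraction is 0.396, twice that bar.

The forecast put east first, with 11.6% for south-west, 8.4% for north-east and 15.2% for east, and its ground reads: “Racemization outruns resolution loss when warm, so east leads”.

The simulation puts east first, with 11.5% for south-west, 8.49% for north-east and 15.2% for east.

Against its ceiling, east's excess reads as an exchange number of 0.631, where 0.656 was reckoned. In east the left-handed step had half its turnover behind it at 2.85 min and the right-handed step at 4.27 min. North-east's exchange number of 0.540 gives 8.03% at full conversion. After 40.0 min north-east still held 1.5% of its left-handed and 3.2% of its right-handed charge and stood at 8.49%, and after 400 min it stood at 7.89%.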